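Everything rests on cutting C1′–C2′ and C3′–C4′ in the substituted half of the naphthalene (ring A: C1′–C4′, C4a′, C8a′). Its C4′–O lies peri to C5′–O and C1′ holds the isoquinoline. This is the imprint of an 8-alkoxyhomophthalic anhydride (aryl C=O becomes C4′, benzylic carbon becomes C1′) joined to a but-2-ynoate (C2′ with its methyl, C3′). One anionic (4+2) annulation with CO2 loss makes both bonds, closes ring A, unveils C4′–OH alone for methylation and turns C7–C1′ into the biaryl axis. The precursor is a racemic 8-benzyloxy-4-(isoquinolin-7-yl) anhydride. Its C7–C1′ bond is made earlier, as an sp3–sp2 bond, by ester α-arylation. The atropisomers are separated last.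

Key step: step 10

Assumption: the SMILES string is binding, so the target carries C4′–OMe and free hydroxyls at C5′ and C8 (C23H21NO3; a 4′,5′-dimethoxy reading of the name would have one more O-methyl group), and, as SMILES cannot show the C7–C1′ axis, the ent-series atropisomer is taken from the racemate in step 14.

Step 1
Reactants: 1 3-methoxy-2-(trimethylsilyl)phenyl trifluoromethanesulfonate; 2 acetylacetone
Product: 5 8-methoxy-1,3-dimethylisoquinoline, via 3-methoxybenzyne 3 (not isolated), via 1-(2-acetyl-3-methoxyphenyl)propan-2-one 4 (not isolated)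
Conditions: 2 (2 equiv), CsF (2.5 equiv), MeCN, 60 °C; then 28% aq NH3, 60 °C
Reagents that add atoms: ammonia, N
Why: Fluoride-triggered 1,2-elimination gives aryne 3, whose terminus remote from the methoxy group is attacked by the acetylacetonate carbon, and the resulting ortho-methoxy aryl anion closes onto a ketone and fragments (aryne acyl-alkylation, a C–C σ-bond insertion), which places the acetyl group next to OMe in 1,5-diketone 4; ammonia, added as soon as 1 is consumed so that aldol closure of 4 gets little time, then builds the pyridine ring by double condensation.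

Step 2
Reactants: 5 8-methoxy-1,3-dimethylisoquinoline
Product: 6 1,3-dimethylisoquinolin-8-ol
Conditions: 48% aq HBr, AcOH, reflux
Reagents that add atoms: none
Why: Acid-mediated aryl methyl ether cleavage (SN2 attack of bromide on the protonated ether), routine for methoxy-substituted quinolines and isoquinolines, and 5 offers no other reactive site.

Step 3
Reactants: 6 1,3-dimethylisoquinolin-8-ol
Product: 7 7-bromo-1,3-dimethylisoquinolin-8-ol
Conditions: NBS (1.0 equiv, slow addition), iPr2NH (10 mol %), CH2Cl2, 0 °C, dark
Reagents that add atoms: N-bromosuccinimide, O=C1CCC(=O)N1Br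
Why: Amine-mediated ortho-selective electrophilic bromination of a phenol: the N-bromoamine formed from NBS and iPr2NH binds to the O–H group by a hydrogen bond and delivers bromine to the neighbouring C7 rather than to the para position C5, as is established for 1-naphthols, while slow addition of one equivalent in the dark holds back dibromination and side-chain bromination.

Step 4
Reactants: 7 7-bromo-1,3-dimethylisoquinolin-8-ol
Product: 8 8-(benzyloxy)-7-bromo-1,3-dimethylisoquinoline
Conditions: BnBr (1.05 equiv), K2CO3, DMF, rt to 50 °C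
Reagents that add atoms: benzyl bromide, BrCc1ccccc1
Why: Williamson ether synthesis, in which the phenoxide reacts much faster than the ring nitrogen because the latter is flanked by the C1 and C3 methyl groups.

Step 5
Reactants: 9 ethyl 2-hydroxy-6-methylbenzoate
Product: 10 ethyl 2-(benzyloxy)-6-methylbenzoate
Conditions: BnBr, K2CO3, DMF, 60 °C
Reagents that add atoms: benzyl bromide, BrCc1ccccc1
Why: Williamson ether synthesis on the salicylate phenol, with gentle heating to overcome its hydrogen bond to the ester.

Step 6
Reactants: 10 ethyl 2-(benzyloxy)-6-methylbenzoate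
Product: 12 ethyl 2-(benzyloxy)-6-(2-ethoxy-2-oxoethyl)benzoate, via benzylic organolithium 11 (not isolated)
Conditions: LiN(iPr)2 (2.2 equiv), THF, −78 °C; (EtO)2CO, −78 °C to 0 °C; 1 M HCl
Reagents that add atoms: diethyl carbonate, CCOC(=O)OCC
Why: Lateral lithiation of an ortho-toluate followed by C-acylation of the benzylic anion with a carbonate (Claisen-type carboxylation), the second equivalent of amide base taking up the more acidic product so that neither proton exchange nor self-condensation of 11 with 10 intervenes.

Step 7
Reactants: 12 ethyl 2-(benzyloxy)-6-(2-ethoxy-2-oxoethyl)benzoate; 8 8-(benzyloxy)-7-bromo-1,3-dimethylisoquinoline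
Product: 14 rac-ethyl 2-(benzyloxy)-6-{1-[8-(benzyloxy)-1,3-dimethylisoquinolin-7-yl]-2-ethoxy-2-oxoethyl}benzoate, via lithium enolate 13 (not isolated)
Conditions: LiN(SiMe3)2, toluene, 0 °C; then 8, Pd(OAc)2 (5 mol %), 2-(dicyclohexylphosphino)-2′-(dimethylamino)biphenyl (10 mol %), 80 °C
Reagents that add atoms: none
Why: Palladium-catalysed α-arylation of an ester enolate (Buchwald–Hartwig type), established for arylacetates and ortho-substituted aryl bromides: zerovalent palladium inserts into C7–Br, enolate 13 displaces bromide and reductive elimination forms the later biaryl bond while its naphthalene-side carbon is still sp3, the new stereocentre being racemic and erased in step 10.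

Step 8
Reactants: 14 rac-ethyl 2-(benzyloxy)-6-{1-[8-(benzyloxy)-1,3-dimethylisoquinolin-7-yl]-2-ethoxy-2-oxoethyl}benzoate
Product: 15 rac-2-(benzyloxy)-6-{[8-(benzyloxy)-1,3-dimethylisoquinolin-7-yl](carboxy)methyl}benzoic acid
Conditions: KOH (10 equiv), EtOH–H2O, reflux; then HCl to pH 5
Reagents that add atoms: water (as hydroxide), O
Why: Ester saponification, in which the carboxylate freed first from the diarylacetate ester assists cleavage of the di-ortho-substituted benzoate through the transient cyclic anhydride, as in the hydrolysis of simple 3-alkoxyhomophthalates, and the amphoteric diacid is collected at its isoelectric point.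

Step 9
Reactants: 15 rac-2-(benzyloxy)-6-{[8-(benzyloxy)-1,3-dimethylisoquinolin-7-yl](carboxy)methyl}benzoic acid
Product: 16 rac-8-(benzyloxy)-4-[8-(benzyloxy)-1,3-dimethylisoquinolin-7-yl]isochromane-1,3-dione
Conditions: Me3SiC≡COEt (1.5 equiv), CH2Cl2, 40 °C; evaporation
Reagents that add atoms: none
Why: Cyclodehydration of a diacid with an alkoxyalkyne (addition of one carboxyl group across the triple bond, then intramolecular acyl transfer) under neutral conditions, chosen instead of hot acetic anhydride because the latter, helped by the basic nitrogen, could acylate the enolisable C4, and because the only by-product is volatile, so that moisture-sensitive 16 is used without purification.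

Step 10
Reactants: 16 rac-8-(benzyloxy)-4-[8-(benzyloxy)-1,3-dimethylisoquinolin-7-yl]isochromane-1,3-dione; 17 ethyl but-2-ynoate
Product: 20 rac-ethyl 8-(benzyloxy)-4-[8-(benzyloxy)-1,3-dimethylisoquinolin-7-yl]-1-hydroxy-3-methyl-2-naphthoate, via sodium enolate 18 (not isolated), via ring-opened carboxylate 19 (not isolated)
Conditions: NaH (1.05 equiv), THF, 0 °C; 17 (3 equiv), 0 °C to 65 °C; AcOH
Reagents that add atoms: none
Why: NaH removes the doubly activated C4–H of 16 (far more acidic than the C1-methyl protons of the isoquinoline), and the benzylic carbon of enolate 18 adds in a Michael reaction to the methyl-bearing β-carbon of 17, forming C1′–C2′. The ester-stabilised vinyl anion so formed attacks the aryl carbonyl of the anhydride in a 6-exo-trig, Dieckmann-type acylation that forms C3′–C4′ and closes ring A, attack on the other carbonyl being ruled out because it would close a four-membered ring, and the anhydride opens to carboxylate 19. As a vinylogous β-keto carboxylate, 19 loses CO2 with aromatisation, which makes the sequence irreversible and flattens the crowded quaternary C1′. This is the Tamura annulation of homophthalic anhydrides with alkynoates, for which 8-alkoxy donors are standard and C4-heteroatom-substituted donors show that a fully substituted C4 can be passed through; a C4-aryl donor with a β-substituted ynoate lies at the edge of that scope, hence the excess of 17 and the option of heating. No stereocentre survives: the C4 centre of 16 is erased in planar 18, the C1′ centre of 19 is lost with CO2, and the C7–C1′ axis, which becomes configurationally stable here, is formed as a racemate. The one selectivity needed, methyl at C2′ next to the isoquinoline and ester at C3′, is secured by the polarisation of the ynoate, and only C4′–OH emerges unprotected.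

Step 11
Reactants: 20 rac-ethyl 8-(benzyloxy)-4-[8-(benzyloxy)-1,3-dimethylisoquinolin-7-yl]-1-hydroxy-3-methyl-2-naphthoate
Product: 22 rac-8-(benzyloxy)-4-[8-(benzyloxy)-1,3-dimethylisoquinolin-7-yl]-3-methylnaphthalen-1-ol, via hydroxy acid 21 (not isolated)
Conditions: KOH, HOCH2CH2OH–H2O, 130 °C, Ar; AcOH to pH 5, then 160 °C
Reagents that add atoms: none
Why: Forcing saponification of the hindered salicylate-type ester, which benzyl ethers and the isoquinoline tolerate, then thermal protodecarboxylation of ortho-hydroxy acid 21 through its keto tautomer, a β-keto acid (reverse Kolbe–Schmitt reaction), helped by relief of strain between the carboxyl group and the C2′ methyl group.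

Step 12
Reactants: 22 rac-8-(benzyloxy)-4-[8-(benzyloxy)-1,3-dimethylisoquinolin-7-yl]-3-methylnaphthalen-1-ol
Product: 23 rac-8-(benzyloxy)-7-[5-(benzyloxy)-4-methoxy-2-methylnaphthalen-1-yl]-1,3-dimethylisoquinoline
Conditions: MeI (1.1 equiv), K2CO3, acetone, rt
Reagents that add atoms: iodomethane, CI
Why: Williamson O-methylation, selective because C4′–OH is the only free hydroxyl (O–C5′ and O–C8 have carried benzyl groups from the start) and because its phenoxide outruns the doubly flanked nitrogen when only a slight excess of MeI is used.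

Step 13
Reactants: 23 rac-8-(benzyloxy)-7-[5-(benzyloxy)-4-methoxy-2-methylnaphthalen-1-yl]-1,3-dimethylisoquinoline
Product: 24 rac-7-(5-hydroxy-4-methoxy-2-methylnaphthalen-1-yl)-1,3-dimethylisoquinolin-8-ol
Conditions: H2 (1 atm), 10% Pd/C, MeOH–EtOAc, rt
Reagents that add atoms: none
Why: Catalytic hydrogenolysis of both aryl benzyl ethers, under neutral conditions at 1 atm so that the isoquinoline, the naphthalene and the methyl ether are left untouched.

Step 14
Reactants: 24 rac-7-(5-hydroxy-4-methoxy-2-methylnaphthalen-1-yl)-1,3-dimethylisoquinolin-8-ol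
Product: 25 ent-dioncophylleine A as defined by the target SMILES (single atropisomer of 24, C7–C1′ axis of the ent series)
Conditions: preparative HPLC, cellulose tris(3,5-dimethylphenylcarbamate) phase, n-hexane–iPrOH–Et2NH, rt
Reagents that add atoms: none
Why: Resolution of the racemate by chromatography on a chiral stationary phase: the axis, flanked by C8–OH, C6–H, the C2′ methyl group and the C8′–H peri position, should not rotate at room temperature, so both atropisomers are stable, and the ent-series enantiomer is assigned by comparing its CD spectrum with a computed one.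

Compound list
1 | 3-methoxy-2-(trimethylsilyl)phenyl trifluoromethanesulfonate | COc1cccc(OS(=O)(=O)C(F)(F)F)c1[Si](C)(C)C | starting material
2 | acetylacetone | CC(=O)CC(C)=O | starting material
3 | 3-methoxybenzyne (not isolated) | COC1=CC=CC#C1 | intermediate
4 | 1-(2-acetyl-3-methoxyphenyl)propan-2-one (not isolated) | COc1cccc(CC(C)=O)c1C(C)=O | intermediate
5 | 8-methoxy-1,3-dimethylisoquinoline | COc1cccc2cc(C)nc(C)c12 | intermediate
6 | 1,3-dimethylisoquinolin-8-ol | Cc1cc2cccc(O)c2c(C)n1 | intermediate
7 | 7-bromo-1,3-dimethylisoquinolin-8-ol | Cc1cc2ccc(Br)c(O)c2c(C)n1 | intermediate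
8 | 8-(benzyloxy)-7-bromo-1,3-dimethylisoquinoline | Cc1cc2ccc(Br)c(OCc3ccccc3)c2c(C)n1 | intermediate
9 | ethyl 2-hydroxy-6-methylbenzoate | CCOC(=O)c1c(C)cccc1O | starting material
10 | ethyl 2-(benzyloxy)-6-methylbenzoate | CCOC(=O)c1c(C)cccc1OCc1ccccc1 | intermediate
11 | ethyl 2-(benzyloxy)-6-(lithiomethyl)benzoate (not isolated) | [Li]Cc1cccc(OCc2ccccc2)c1C(=O)OCC | intermediate
12 | ethyl 2-(benzyloxy)-6-(2-ethoxy-2-oxoethyl)benzoate | CCOC(=O)Cc1cccc(OCc2ccccc2)c1C(=O)OCC | intermediate
13 | lithium enolate of 12 at the acetate arm (not isolated) | [Li+].CCOC([O-])=Cc1cccc(OCc2ccccc2)c1C(=O)OCC | intermediate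
14 | rac-ethyl 2-(benzyloxy)-6-{1-[8-(benzyloxy)-1,3-dimethylisoquinolin-7-yl]-2-ethoxy-2-oxoethyl}benzoate | CCOC(=O)C(c1ccc2cc(C)nc(C)c2c1OCc1ccccc1)c1cccc(OCc2ccccc2)c1C(=O)OCC | intermediate
15 | rac-2-(benzyloxy)-6-{[8-(benzyloxy)-1,3-dimethylisoquinolin-7-yl](carboxy)methyl}benzoic acid | OC(=O)C(c1ccc2cc(C)nc(C)c2c1OCc1ccccc1)c1cccc(OCc2ccccc2)c1C(O)=O | intermediate
16 | rac-8-(benzyloxy)-4-[8-(benzyloxy)-1,3-dimethylisoquinolin-7-yl]isochromane-1,3-dione | O=C1OC(=O)C(c2ccc3cc(C)nc(C)c3c2OCc2ccccc2)c2cccc(OCc3ccccc3)c12 | intermediate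
17 | ethyl but-2-ynoate | CCOC(=O)C#CC | starting material
18 | sodium enolate of 16 (not isolated) | [Na+].[O-]C1=C(c2ccc3cc(C)nc(C)c3c2OCc2ccccc2)c2cccc(OCc3ccccc3)c2C(=O)O1 | intermediate
19 | sodium rac-5-(benzyloxy)-1-[8-(benzyloxy)-1,3-dimethylisoquinolin-7-yl]-3-(ethoxycarbonyl)-2-methyl-4-oxo-1,4-dihydronaphthalene-1-carboxylate (not isolated) | [Na+].CCOC(=O)C1=C(C)C(C([O-])=O)(c2ccc3cc(C)nc(C)c3c2OCc2ccccc2)c2cccc(OCc3ccccc3)c2C1=O | intermediate
20 | rac-ethyl 8-(benzyloxy)-4-[8-(benzyloxy)-1,3-dimethylisoquinolin-7-yl]-1-hydroxy-3-methyl-2-naphthoate (racemic at the axis) | CCOC(=O)c1c(C)c(-c2ccc3cc(C)nc(C)c3c2OCc2ccccc2)c2cccc(OCc3ccccc3)c2c1O | intermediate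
21 | rac-8-(benzyloxy)-4-[8-(benzyloxy)-1,3-dimethylisoquinolin-7-yl]-1-hydroxy-3-methyl-2-naphthoic acid (not isolated) | OC(=O)c1c(C)c(-c2ccc3cc(C)nc(C)c3c2OCc2ccccc2)c2cccc(OCc3ccccc3)c2c1O | intermediate
22 | rac-8-(benzyloxy)-4-[8-(benzyloxy)-1,3-dimethylisoquinolin-7-yl]-3-methylnaphthalen-1-ol | Cc1cc(O)c2c(OCc3ccccc3)cccc2c1-c1ccc2cc(C)nc(C)c2c1OCc1ccccc1 | intermediate
23 | rac-8-(benzyloxy)-7-[5-(benzyloxy)-4-methoxy-2-methylnaphthalen-1-yl]-1,3-dimethylisoquinoline | COc1cc(C)c(-c2ccc3cc(C)nc(C)c3c2OCc2ccccc2)c2cccc(OCc3ccccc3)c12 | intermediate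
24 | rac-7-(5-hydroxy-4-methoxy-2-methylnaphthalen-1-yl)-1,3-dimethylisoquinolin-8-ol (both atropisomers) | COc1cc(C)c(-c2ccc3cc(C)nc(C)c3c2O)c2cccc(O)c12 | intermediate
25 | ent-dioncophylleine A as defined by the target SMILES (single atropisomer, axis not expressible in SMILES) | COc1cc(C)c(-c2ccc3cc(C)nc(C)c3c2O)c2cccc(O)c12 | target

Total step count: 14 (13 reactions and one separation).
Longest linear sequence: 12 steps (steps 1–4, then 7–14); the side branch is steps 5–6.

Steps most likely to fail

Step 10. The stabilised enolate is flanked by two ortho-substituted aryl groups and may add too slowly to the β-substituted ynoate. Isomerisation and oligomerisation of the ynoate, or hydrolytic and decarboxylative decay of the anhydride, would then win. In the fallback, ring A is built on the unsubstituted donor and the aryl–aryl bond is made afterwards by cross-coupling. It sets out from 12, 17 and 8 and comes back at 20.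
- Saponification of 12 (KOH, aq EtOH, reflux) should give 2-(benzyloxy)-6-(carboxymethyl)benzoic acid F1.
- Me3SiC≡COEt should dehydrate it to 8-(benzyloxy)isochromane-1,3-dione F2.
- The standard Tamura annulation of F2 with 17 (NaH, THF) should give ethyl 8-(benzyloxy)-1-hydroxy-3-methyl-2-naphthoate F3.
- NBS (MeCN, 0 °C) should brominate it para to the hydroxyl to give ethyl 8-(benzyloxy)-4-bromo-1-hydroxy-3-methyl-2-naphthoate F4.
- Miyaura borylation of 8 (B2pin2, PdCl2(dppf), KOAc, dioxane, 90 °C) should give 8-(benzyloxy)-1,3-dimethyl-7-(4,4,5,5-tetramethyl-1,3,2-dioxaborolan-2-yl)isoquinoline F5.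
- Suzuki–Miyaura coupling of F4 with F5 (Pd2(dba)3, 2-dicyclohexylphosphino-2′,6′-dimethoxybiphenyl, K3PO4, toluene–H2O, 100 °C) should give 20. This type of coupling is established for tri-ortho-substituted biaryls.

Step 7. Reductive elimination from the crowded arylpalladium enolate may be slow, so that hydrodebromination takes over. The amide base may also attack the C1-methyl protons of the isoquinoline. In the fallback, the polarity of both partners is reversed and no strong base meets the isoquinoline. It sets out from 13 and 8 and comes back at 14.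
- Quenching enolate 13 with NBS (THF, −78 °C) should give ethyl 2-(benzyloxy)-6-(1-bromo-2-ethoxy-2-oxoethyl)benzoate F6.
- Bromide 8 is borylated as above to the pinacol boronate F5.
- The nickel-catalysed Suzuki-type arylation of α-bromo esters (Ni(PPh3)4, K3PO4, toluene, 60–80 °C) should join F6 and F5 to give 14. It runs through an α-ester radical rather than through enolate transfer to an arylpalladium bromide.

Step 1. Base-induced intramolecular aldol closure of the 1,5-diketone, or a second arylation of the diketone, may run ahead of the ammonia condensation. The fallback uses the best-documented partner of the aryne acyl-alkylation and installs the C3 methyl group afterwards. It sets out from 1 and comes back at 5.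
- Compound 1 and methyl acetoacetate (CsF, MeCN, 80 °C) should give methyl 2-(2-acetyl-3-methoxyphenyl)acetate F7.
- Aqueous NH3 (60 °C) should close it to 8-methoxy-1-methylisoquinolin-3-ol F8.
- Tf2O and pyridine should give 8-methoxy-1-methylisoquinolin-3-yl trifluoromethanesulfonate F9.
- Suzuki–Miyaura methylation with trimethylboroxine (Pd(PPh3)4, K2CO3, dioxane, 100 °C) should give 5.

Further compounds
F1 | step 10 | 2-(benzyloxy)-6-(carboxymethyl)benzoic acid | OC(=O)Cc1cccc(OCc2ccccc2)c1C(O)=O
F2 | step 10 | 8-(benzyloxy)isochromane-1,3-dione | O=C1Cc2cccc(OCc3ccccc3)c2C(=O)O1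
F3 | step 10 | ethyl 8-(benzyloxy)-1-hydroxy-3-methyl-2-naphthoate | CCOC(=O)c1c(C)cc2cccc(OCc3ccccc3)c2c1O
F4 | step 10 | ethyl 8-(benzyloxy)-4-bromo-1-hydroxy-3-methyl-2-naphthoate | CCOC(=O)c1c(C)c(Br)c2cccc(OCc3ccccc3)c2c1O
F5 | step 10 | 8-(benzyloxy)-1,3-dimethyl-7-(4,4,5,5-tetramethyl-1,3,2-dioxaborolan-2-yl)isoquinoline | Cc1cc2ccc(B3OC(C)(C)C(C)(C)O3)c(OCc3ccccc3)c2c(C)n1
F6 | step 7 | ethyl 2-(benzyloxy)-6-(1-bromo-2-ethoxy-2-oxoethyl)benzoate (racemic) | CCOC(=O)C(Br)c1cccc(OCc2ccccc2)c1C(=O)OCC
F7 | step 1 | methyl 2-(2-acetyl-3-methoxyphenyl)acetate | COC(=O)Cc1cccc(OC)c1C(C)=O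
F8 | step 1 | 8-methoxy-1-methylisoquinolin-3-ol | COc1cccc2cc(O)nc(C)c12
F9 | step 1 | 8-methoxy-1-methylisoquinolin-3-yl trifluoromethanesulfonate | COc1cccc2cc(OS(=O)(=O)C(F)(F)F)nc(C)c12
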